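0.446 h is the number to carry through this flask. It is the settling half-life, the time in which the gap between D and its plateau halves; the usual term is relaxation half-life.

| flask | J | remark | time |
|---|---|---|---|
| north | 0.19 M | the very flask that is asked about, followed so far |  |
| west | 0.095 M | run made earlier |  |
| flask | 0.19 M |  | 10 h |

- north (time / h: D / %): 0.250: 24; 0.833: 52; 1.33: 60; 2.00: 71; 3.00: 71; 4.00: 68; 5.00: 71
- west (time / h: D / %): 0.200: 14; 0.667: 45; 1.00: 63; 1.50: 71; 2.50: 82; 3.00: 81; 4.00: 78

(readings scatter by 2 percentage points)



- amount of D in percent of the J charged, at 30 min, 2.5 h and 10 h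

You read it from the north run. Take the plateau as 71%, the reading at 3.00 h. The gap then shrinks between the readings at 0.250 h and 0.833 h, and that shrinkage gives the number.

Now climb the ladder of times. The rise comes first, and for the asked flask my reckoning at 30 min is 38.4%. The plateau comes next. At 2.5 h the same rule gives 69.5%, so by this reckoning nearly all of the rise is done. The last rung is any drift. The north run reads 71% at 2.00 h and 71% at 5.00 h, so within a scatter of 2 percentage points it shows none. I hold 71% at 10 h and lean low.

Test the rule on the west run. Its own readings give 0.532 h. With 82%, its reading at 2.50 h, taken as the plateau, that predicts 59.7% at 1.00 h, and the reading is 63%.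

The forecast gives 38%, 70% and 70%. At 10 h it stands a point below mine, and it adds that “slow loss of D can't be excluded”.

This flask gives 37.2%, 69.6% and 67.9%.

    J ⇌ D + X (K = 0.490 M, k = 2.80 × 10⁻⁴ s⁻¹)
    2 J → G (k = 1.40 × 10⁻⁴ M⁻¹ s⁻¹)

Your settling half-life, read from the north run, goes 22.4 times into 10 h, and the relaxation half-life of J and D + X by this step alone, both ways together, is 0.450 h at that time, short against 10 h. In this flask D stands at 70.0% at 5.00 h and 67.9% at 10.0 h, while G, which holds two J, goes from 11.4% to 14.6%.

The data were generated by integration from invented constants; the scatter is artificial.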